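**Assumption:** the SMILES is read literally as (1R,2R,3R), which places the C1 aroyl, C2 aryl and C3 aryl groups on one face of the indane (all-cis). Labels C1, C2, C3, C3a and ring A (the fused resorcinol ring) follow the indane numbering of the target, also in open-chain precursors.

## Retrosynthetic overview

1. Target 13 ← hexamethyl ether ketone 12 ← carbinol 11; the future carbonyl carbon is carried as the purchased stereocentre of (R)-4-methoxymandelic acid and oxidised only at the end.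
2. The all-cis C2/C3 centres ← hydrogenation of the C2=C3 bond of indene 9 from the face opposite the C1 side chain.
3. Five-membered ring (the only ring formed) ← dehydrative Friedel–Crafts closure C3–C3a of ketone 8.
4. C1–aryl (ring A) and C2–aryl bonds ← one electroreductive nickel-catalysed vicinal diarylation of enone 6 with two molecules of 1-bromo-3,5-dimethoxybenzene; C1 is set by the adjacent mandelate stereocentre.
5. Enone 6 ← Wittig olefination of the mandelate-derived aldehyde 5.

## Route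

Step 1
Reactants: 1 (2R)-2-hydroxy-2-(4-methoxyphenyl)acetic acid
Product: 2 methyl (2R)-2-hydroxy-2-(4-methoxyphenyl)acetate
Conditions: MeOH, H2SO4 (cat.), 25 °C
Reagents that add atoms: methanol, CO
Why: Fischer esterification; the stereocentre is untouched because the adjacent carboxyl group disfavours benzylic ionisation.

Step 2
Reactants: 2 methyl (2R)-2-hydroxy-2-(4-methoxyphenyl)acetate
Product: 3 methyl (2R)-2-[(tert-butyldimethylsilyl)oxy]-2-(4-methoxyphenyl)acetate
Conditions: TBSCl, imidazole, DMF, 25 °C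
Reagents that add atoms: tert-butyldimethylsilyl chloride, CC(C)(C)[Si](C)(C)Cl
Why: Silyl ether protection of the secondary alcohol; a silyloxy group is a poor leaving group and a good Felkin–Anh control element for step 4.

Step 3
Reactants: 3 methyl (2R)-2-[(tert-butyldimethylsilyl)oxy]-2-(4-methoxyphenyl)acetate; 4 1-(4-methoxyphenyl)-2-(triphenyl-λ5-phosphanylidene)ethan-1-one
Product: 6 (2E,4S)-4-[(tert-butyldimethylsilyl)oxy]-1,4-bis(4-methoxyphenyl)but-2-en-1-one, via aldehyde 5 (not isolated)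
Conditions: i-Bu2AlH (1.05 equiv), CH2Cl2, −78 °C; then 4, −78 → 25 °C
Reagents that add atoms: none
Why: Partial ester reduction followed by in situ Wittig olefination with a stabilised keto-ylide, which is E-selective and base-free, so the α-silyloxy aldehyde is not racemised (the descriptor changes from R to S only through CIP priorities).

Step 4
Reactants: 6 (2E,4S)-4-[(tert-butyldimethylsilyl)oxy]-1,4-bis(4-methoxyphenyl)but-2-en-1-one; 7 1-bromo-3,5-dimethoxybenzene (3 equiv)
Product: 8 (3R,4S)-4-[(tert-butyldimethylsilyl)oxy]-2,3-bis(3,5-dimethoxyphenyl)-1,4-bis(4-methoxyphenyl)butan-1-one (both C2 epimers)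
Conditions: NiBr2(dme) (10 mol%), 4,4'-di-tert-butyl-2,2'-bipyridine (12 mol%), Bu4NBr, DMA, undivided cell, Zn anode, Ni-foam cathode, 4 mA, 2.3 F/mol, 25 °C
Reagents that add atoms: none
Why: Proposed new method: cathodically generated zerovalent nickel inserts into the C–Br bond of 7 and the aryl–nickel adds 1,4 to the E-enone, delivering the aryl group to C1 anti to the C–OSi bond (Felkin–Anh arrangement with H eclipsing the alkene), which sets C1 (3R in 8); the nickel enolate, relayed as the zinc enolate by Zn2+ from the anode, is then arylated at C2 by a second aryl–nickel bromide through C–C reductive elimination, so both 3,5-dimethoxyphenyl groups enter in one two-electron vicinal diarylation; the closest known reactions are nickel-catalysed electroreductive conjugate addition of aryl bromides to enones, nickel-catalysed reductive 1,2-diarylation of vinylarenes and α-arylation of zinc enolates, none of which has been shown across an enone C=C or under control of a γ-stereocentre.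

Step 5
Reactants: 8 (3R,4S)-4-[(tert-butyldimethylsilyl)oxy]-2,3-bis(3,5-dimethoxyphenyl)-1,4-bis(4-methoxyphenyl)butan-1-one
Product: 9 tert-butyl{(S)-[(1S)-2-(3,5-dimethoxyphenyl)-4,6-dimethoxy-3-(4-methoxyphenyl)-1H-inden-1-yl](4-methoxyphenyl)methoxy}dimethylsilane
Conditions: Tf2O (1.1 equiv), 2,6-di-tert-butyl-4-methylpyridine (2.5 equiv), CH2Cl2, −78 → 25 °C
Reagents that add atoms: none
Why: Dehydrative intramolecular Friedel–Crafts cyclisation (cyclodehydration): O-triflation turns the ketone carbon (C3) into an anisyl-stabilised carbenium ion that is captured by the ortho carbon of the dimethoxyphenyl ring on C1 (five-membered ring, ortho/para to both OMe groups; the ring on C2 could only close a three-membered ring), and loss of TfOH gives the C2=C3 indene, which removes the unselective C2 centre while the hindered pyridine keeps the medium acid-free for the benzylic silyl ether (C1 is unchanged in space; its descriptor becomes S through CIP priorities).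

Step 6
Reactants: 9 tert-butyl{(S)-[(1S)-2-(3,5-dimethoxyphenyl)-4,6-dimethoxy-3-(4-methoxyphenyl)-1H-inden-1-yl](4-methoxyphenyl)methoxy}dimethylsilane
Product: 10 tert-butyl{(S)-[(1R,2R,3R)-2-(3,5-dimethoxyphenyl)-4,6-dimethoxy-3-(4-methoxyphenyl)-2,3-dihydro-1H-inden-1-yl](4-methoxyphenyl)methoxy}dimethylsilane
Conditions: H2 (4 atm), 10% Pd/C, EtOAc, 25 °C
Reagents that add atoms: none
Why: Heterogeneous syn hydrogenation; the catalyst reaches the tetrasubstituted C2=C3 bond from the face opposite the bulky C1 side chain, so both new hydrogens are cis to H-1 and the three substituents end up mutually cis (2R and 3R set by C1).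

Step 7
Reactants: 10 tert-butyl{(S)-[(1R,2R,3R)-2-(3,5-dimethoxyphenyl)-4,6-dimethoxy-3-(4-methoxyphenyl)-2,3-dihydro-1H-inden-1-yl](4-methoxyphenyl)methoxy}dimethylsilane
Product: 11 (S)-[(1R,2R,3R)-2-(3,5-dimethoxyphenyl)-4,6-dimethoxy-3-(4-methoxyphenyl)-2,3-dihydro-1H-inden-1-yl](4-methoxyphenyl)methanol
Conditions: Bu4NF, THF, 0 → 25 °C
Reagents that add atoms: none
Why: Fluoride-mediated desilylation; no ring stereocentre is acidic at the carbinol stage.

Step 8
Reactants: 11 (S)-[(1R,2R,3R)-2-(3,5-dimethoxyphenyl)-4,6-dimethoxy-3-(4-methoxyphenyl)-2,3-dihydro-1H-inden-1-yl](4-methoxyphenyl)methanol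
Product: 12 [(1R,2R,3R)-2-(3,5-dimethoxyphenyl)-4,6-dimethoxy-3-(4-methoxyphenyl)-2,3-dihydro-1H-inden-1-yl](4-methoxyphenyl)methanone
Conditions: Dess–Martin periodinane (1.3 equiv), CH2Cl2, 0 → 25 °C
Reagents that add atoms: none
Why: Dess–Martin oxidation without base converts the purchased carbinol centre into the aryl ketone without enolising the now α-positioned, kinetically cis C1 centre.

Step 9
Reactants: 12 [(1R,2R,3R)-2-(3,5-dimethoxyphenyl)-4,6-dimethoxy-3-(4-methoxyphenyl)-2,3-dihydro-1H-inden-1-yl](4-methoxyphenyl)methanone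
Product: 13 [(1R,2R,3R)-2-(3,5-dihydroxyphenyl)-4,6-dihydroxy-3-(4-hydroxyphenyl)-2,3-dihydro-1H-inden-1-yl](4-hydroxyphenyl)methanone
Conditions: BBr3 (12 equiv), CH2Cl2, −78 → 0 °C; then H2O, 0 °C
Reagents that add atoms: none
Why: Lewis-acid cleavage of the six aryl methyl ethers (BBr3 demethylation), run cold and base-free so that the cis α-aryl ketone centre at C1 is not equilibrated.

## Compound list

1 | (2R)-2-hydroxy-2-(4-methoxyphenyl)acetic acid, (R)-4-methoxymandelic acid | O[C@@H](C(=O)O)c1ccc(OC)cc1 | starting material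
2 | methyl (2R)-2-hydroxy-2-(4-methoxyphenyl)acetate | O[C@@H](C(=O)OC)c1ccc(OC)cc1 | intermediate
3 | methyl (2R)-2-[(tert-butyldimethylsilyl)oxy]-2-(4-methoxyphenyl)acetate | CC(C)(C)[Si](C)(C)O[C@@H](C(=O)OC)c1ccc(OC)cc1 | intermediate
4 | 1-(4-methoxyphenyl)-2-(triphenyl-λ5-phosphanylidene)ethan-1-one | O=C(C=P(c1ccccc1)(c1ccccc1)c1ccccc1)c1ccc(OC)cc1 | starting material
5 | (2R)-2-[(tert-butyldimethylsilyl)oxy]-2-(4-methoxyphenyl)acetaldehyde | CC(C)(C)[Si](C)(C)O[C@@H](C=O)c1ccc(OC)cc1 | intermediate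
6 | (2E,4S)-4-[(tert-butyldimethylsilyl)oxy]-1,4-bis(4-methoxyphenyl)but-2-en-1-one | CC(C)(C)[Si](C)(C)O[C@@H](/C=C/C(=O)c1ccc(OC)cc1)c1ccc(OC)cc1 | intermediate
7 | 1-bromo-3,5-dimethoxybenzene | COc1cc(Br)cc(OC)c1 | starting material
8 | (3R,4S)-4-[(tert-butyldimethylsilyl)oxy]-2,3-bis(3,5-dimethoxyphenyl)-1,4-bis(4-methoxyphenyl)butan-1-one, mixture of C2 epimers | CC(C)(C)[Si](C)(C)O[C@H](c1ccc(OC)cc1)[C@@H](c1cc(OC)cc(OC)c1)C(c1cc(OC)cc(OC)c1)C(=O)c1ccc(OC)cc1 | intermediate
9 | tert-butyl{(S)-[(1S)-2-(3,5-dimethoxyphenyl)-4,6-dimethoxy-3-(4-methoxyphenyl)-1H-inden-1-yl](4-methoxyphenyl)methoxy}dimethylsilane | CC(C)(C)[Si](C)(C)O[C@H](c1ccc(OC)cc1)[C@@H]1C(c2cc(OC)cc(OC)c2)=C(c2ccc(OC)cc2)c2c(OC)cc(OC)cc21 | intermediate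
10 | tert-butyl{(S)-[(1R,2R,3R)-2-(3,5-dimethoxyphenyl)-4,6-dimethoxy-3-(4-methoxyphenyl)-2,3-dihydro-1H-inden-1-yl](4-methoxyphenyl)methoxy}dimethylsilane | CC(C)(C)[Si](C)(C)O[C@H](c1ccc(OC)cc1)[C@H]1c2cc(OC)cc(OC)c2[C@@H](c2ccc(OC)cc2)[C@H]1c1cc(OC)cc(OC)c1 | intermediate
11 | (S)-[(1R,2R,3R)-2-(3,5-dimethoxyphenyl)-4,6-dimethoxy-3-(4-methoxyphenyl)-2,3-dihydro-1H-inden-1-yl](4-methoxyphenyl)methanol | O[C@H](c1ccc(OC)cc1)[C@H]1c2cc(OC)cc(OC)c2[C@@H](c2ccc(OC)cc2)[C@H]1c1cc(OC)cc(OC)c1 | intermediate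
12 | [(1R,2R,3R)-2-(3,5-dimethoxyphenyl)-4,6-dimethoxy-3-(4-methoxyphenyl)-2,3-dihydro-1H-inden-1-yl](4-methoxyphenyl)methanone | O=C(c1ccc(OC)cc1)[C@H]1c2cc(OC)cc(OC)c2[C@@H](c2ccc(OC)cc2)[C@H]1c1cc(OC)cc(OC)c1 | intermediate
13 | [(1R,2R,3R)-2-(3,5-dihydroxyphenyl)-4,6-dihydroxy-3-(4-hydroxyphenyl)-2,3-dihydro-1H-inden-1-yl](4-hydroxyphenyl)methanone | O=C(c1ccc(O)cc1)[C@H]1c2cc(O)cc(O)c2[C@@H](c2ccc(O)cc2)[C@H]1c1cc(O)cc(O)c1 | target

## Step count and risks

Total step count: 9. Longest linear sequence: 9 steps (1 → 13); compounds 4 and 7 are bought.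

Steps most likely to fail:

**Step 4 (the new vicinal diarylation).** The second arylation at the hindered C2 may lose to protonation of the enolate, and the facial sense at C1 rests on the Felkin–Anh precedent for cuprates. Fallback with known chemistry, from 6: copper-catalysed conjugate addition of (3,5-dimethoxyphenyl)magnesium bromide (made from 7 and Mg; CuBr·SMe2 20 mol%, THF, −40 °C, then aqueous NH4Cl) gives the anti adduct (3R,4S)-4-[(tert-butyldimethylsilyl)oxy]-3-(3,5-dimethoxyphenyl)-1,4-bis(4-methoxyphenyl)butan-1-one F1. Palladium-catalysed α-arylation of this ketone with 7 (Pd(OAc)2, P(t-Bu)3·HBF4, NaOtBu, toluene, 70 °C) then installs the second aryl group and rejoins the route at 8.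

**Step 5 (Tf2O cyclodehydration).** The O-triflylated ketone may simply lose a proton to give a stable enol triflate, or the silyloxy oxygen may compete with the arene. Fallback, from 8: deprotonation with KN(SiMe3)2 (THF, −78 °C) and trapping with nonafluorobutanesulfonyl fluoride gives the isolable (3S,4S)-4-[(tert-butyldimethylsilyl)oxy]-2,3-bis(3,5-dimethoxyphenyl)-1,4-bis(4-methoxyphenyl)but-1-en-1-yl nonafluorobutane-1-sulfonate F2 (E/Z mixture). A palladium-catalysed intramolecular C–H alkenylation of ring A (Pd(OAc)2, PCy3·HBF4, K2CO3, pivalic acid, DMA, 110 °C) then closes the C3–C3a bond without any cationic intermediate and rejoins the route at 9.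

**Step 9 (sixfold demethylation next to the epimerisable cis C1 centre).** BBr3 may enolise the ketone and drift C1 to the more stable trans arrangement. Fallback, from 12: C1 is no longer preserved but set again at the end.
- Demethylation with BBr3 at 25 °C without regard to C1 gives 13 mixed with, or wholly as, its C1 epimer [(1S,2R,3R)-2-(3,5-dihydroxyphenyl)-4,6-dihydroxy-3-(4-hydroxyphenyl)-2,3-dihydro-1H-inden-1-yl](4-hydroxyphenyl)methanone F3.
- Exhaustive silylation (TBSOTf, Et3N, CH2Cl2) converts both epimers into one compound in which C1 is planar: (2S,3R)-1-{[(tert-butyldimethylsilyl)oxy][4-[(tert-butyldimethylsilyl)oxy]phenyl]methylidene}-2-{3,5-bis[(tert-butyldimethylsilyl)oxy]phenyl}-4,6-bis[(tert-butyldimethylsilyl)oxy]-3-{4-[(tert-butyldimethylsilyl)oxy]phenyl}-2,3-dihydro-1H-indene F4, with six aryl silyl ethers and an exocyclic silyl enol ether.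
- HF·pyridine in THF/pyridine at −20 °C removes all silyl groups, and the liberated enol is protonated at C1 from the open face opposite the C2 and C3 aryl groups (Zimmerman-type kinetic protonation), giving the all-cis ketone 13.

Further compounds

F1 | step 4 | (3R,4S)-4-[(tert-butyldimethylsilyl)oxy]-3-(3,5-dimethoxyphenyl)-1,4-bis(4-methoxyphenyl)butan-1-one | CC(C)(C)[Si](C)(C)O[C@H](c1ccc(OC)cc1)[C@@H](c1cc(OC)cc(OC)c1)CC(=O)c1ccc(OC)cc1
F2 | step 5 | (3S,4S)-4-[(tert-butyldimethylsilyl)oxy]-2,3-bis(3,5-dimethoxyphenyl)-1,4-bis(4-methoxyphenyl)but-1-en-1-yl nonafluorobutane-1-sulfonate (E/Z mixture) | CC(C)(C)[Si](C)(C)O[C@H](c1ccc(OC)cc1)[C@@H](c1cc(OC)cc(OC)c1)C(c1cc(OC)cc(OC)c1)=C(OS(=O)(=O)C(F)(F)C(F)(F)C(F)(F)C(F)(F)F)c1ccc(OC)cc1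
F3 | step 9 | [(1S,2R,3R)-2-(3,5-dihydroxyphenyl)-4,6-dihydroxy-3-(4-hydroxyphenyl)-2,3-dihydro-1H-inden-1-yl](4-hydroxyphenyl)methanone | O=C(c1ccc(O)cc1)[C@@H]1c2cc(O)cc(O)c2[C@@H](c2ccc(O)cc2)[C@H]1c1cc(O)cc(O)c1
F4 | step 9 | (2S,3R)-1-{[(tert-butyldimethylsilyl)oxy][4-[(tert-butyldimethylsilyl)oxy]phenyl]methylidene}-2-{3,5-bis[(tert-butyldimethylsilyl)oxy]phenyl}-4,6-bis[(tert-butyldimethylsilyl)oxy]-3-{4-[(tert-butyldimethylsilyl)oxy]phenyl}-2,3-dihydro-1H-indene (enol ether geometry unspecified) | C(O[Si](C)(C)C(C)(C)C)(c1ccc(O[Si](C)(C)C(C)(C)C)cc1)=C1c2cc(O[Si](C)(C)C(C)(C)C)cc(O[Si](C)(C)C(C)(C)C)c2[C@@H](c2ccc(O[Si](C)(C)C(C)(C)C)cc2)[C@H]1c1cc(O[Si](C)(C)C(C)(C)C)cc(O[Si](C)(C)C(C)(C)C)c1
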